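The route is built on the spiro carbon C3, the one unsubstituted carbon of the acylphloroglucinol ring (C1–C2–C3–C4–C5–C9), which in the target carries both cyclopentane bonds C3–C11 and C3–C14. One operation lets this carbon add to the β-carbon of an enantiopure chloro enal under iminium catalysis and then, as the para carbon of a phenolate, displace the C14 chloride, closing the cyclopentane C3–C11–C12–C13–C14 and dearomatizing the ring. The precursors are 2-isobutyryl-4-geranylphloroglucinol, carried as the methyl ether of its C2 oxygen, and (S,E)-5-(chloromethyl)-4,4,6-trimethylhepta-2,6-dienal. The cage bonds C5–C6 and C1–C8 are then made one after the other.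

Key step: step 9

Assumption: atom numbers are those of the target (C1 isobutyryl, C5 geranyl, C9 one-carbon bridge, C6–C7–C8 with gem-dimethyl C8, C10–C11 bridge, C12 gem-dimethyl, C13 isopropenyl, C14); the C2 oxygen is carried as a methyl ether that is lost in step 14, and lactol–aldehyde equilibria are drawn as the aldehyde.

Step 1
Reactants: 1 5-methoxyresorcinol; 2 isobutyric acid
Product: 3 1-(2,4-dihydroxy-6-methoxyphenyl)-2-methylpropan-1-one
Conditions: BF3·OEt2 (neat), 80 °C; aq. NaOAc
Reagents that add atoms: none
Why: Friedel–Crafts acylation, in which the boron-chelated 2-hydroxyaryl ketone resists a second acylation and the two equivalent positions flanked by OH and OMe should be favoured over the position between the hydroxyls, the minor regioisomer being removed by chromatography.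

Step 2
Reactants: 3 1-(2,4-dihydroxy-6-methoxyphenyl)-2-methylpropan-1-one; 4 geranyl bromide
Product: 5 1-[3-[(2E)-3,7-dimethylocta-2,6-dien-1-yl]-2,4-dihydroxy-6-methoxyphenyl]-2-methylpropan-1-one
Conditions: 10 % aq. KOH, 0 °C to rt
Reagents that add atoms: none
Why: C-alkylation of the phenolate by an allylic halide in water should go to the ring carbon flanked by both free hydroxyls (C5), the usual site of C-prenylation of acylphloroglucinols, and leaves C3 as the only unsubstituted ring carbon.

Step 3
Reactants: 6 furan-2(5H)-one; 7 4,4,5,5-tetramethyl-2-(prop-1-en-2-yl)-1,3,2-dioxaborolane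
Product: 8 (R)-4-(prop-1-en-2-yl)dihydrofuran-2(3H)-one
Conditions: [Rh(OH)(cod)]2 (2.5 mol %), (R)-BINAP (6 mol %), KOH (cat.), dioxane–H2O, 40 °C
Reagents that add atoms: none
Why: Hayashi–Miyaura conjugate addition, in which the (R)-BINAP–rhodium alkenyl species (the ligand antipode of the one that gives (S)-3-substituted cyclic ketones) should add to one face of the butenolide and set the future C13 as the (R)-lactone.

Step 4
Reactants: 8 (R)-4-(prop-1-en-2-yl)dihydrofuran-2(3H)-one
Product: 10 (S)-3,3-dimethyl-4-(prop-1-en-2-yl)dihydrofuran-2(3H)-one, via monomethyl lactone 9 (not isolated)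
Conditions: LiN(i-Pr)2 (1.1 equiv), THF, −78 °C, MeI; then LiN(i-Pr)2 (1.2 equiv), MeI, −78 to 0 °C
Reagents that add atoms: iodomethane, CI
Why: Two successive lactone enolate alkylations build the gem-dimethyl carbon C12, while the stereocentre is β to the carbonyl, not enolizable, and therefore untouched (the descriptor changes only through priorities).

Step 5
Reactants: 10 (S)-3,3-dimethyl-4-(prop-1-en-2-yl)dihydrofuran-2(3H)-one
Product: 11 (4S)-3,3-dimethyl-4-(prop-1-en-2-yl)tetrahydrofuran-2-ol (anomers)
Conditions: i-Bu2AlH (1.1 equiv), CH2Cl2, −78 °C; aq. KNaC4H4O6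
Reagents that add atoms: none
Why: Partial reduction of a lactone to the lactol should stop at the aluminium hemiacetal at −78 °C, helped by the α-quaternary carbon.

Step 6
Reactants: 11 (4S)-3,3-dimethyl-4-(prop-1-en-2-yl)tetrahydrofuran-2-ol
Product: 12 (S)-3,3-dimethyl-2-(prop-1-en-2-yl)pent-4-en-1-ol
Conditions: Ph3PCH3Br (3 equiv), KOt-Bu (3 equiv), THF, 0 to 50 °C
Reagents that add atoms: methyltriphenylphosphonium bromide, C[P+](c1ccccc1)(c1ccccc1)c1ccccc1.[Br-]
Why: Wittig methylenation of the lactol through its hydroxy aldehyde tautomer, in which the small unstabilized ylide tolerates the neopentyl aldehyde and sets free the C14 hydroxyl and the C10=C11 vinyl group.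

Step 7
Reactants: 12 (S)-3,3-dimethyl-2-(prop-1-en-2-yl)pent-4-en-1-ol
Product: 13 (S)-4-(chloromethyl)-3,3,5-trimethylhexa-1,5-diene
Conditions: PPh3, CCl4, 60 °C
Reagents that add atoms: carbon tetrachloride, ClC(Cl)(Cl)Cl
Why: Appel reaction, an SN2 displacement at the primary carbon C14 that leaves the stereocentre and the alkenes alone and is done before the enal is made so that no hydroxy enal prone to oxa-Michael closure arises.

Step 8
Reactants: 13 (S)-4-(chloromethyl)-3,3,5-trimethylhexa-1,5-diene; 14 (E)-but-2-enal
Product: 15 (S,E)-5-(chloromethyl)-4,4,6-trimethylhepta-2,6-dienal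
Conditions: second-generation Hoveyda–Grubbs catalyst (5 mol %), 14 (5 equiv), CH2Cl2, 40 °C
Reagents that add atoms: none
Why: Olefin cross-metathesis of the monosubstituted vinyl group with an electron-poor partner should be selective because the 1,1-disubstituted isopropenyl group does not enter the catalytic cycle, and it gives the (E)-enal under thermodynamic control.

Step 9
Reactants: 5 1-[3-[(2E)-3,7-dimethylocta-2,6-dien-1-yl]-2,4-dihydroxy-6-methoxyphenyl]-2-methylpropan-1-one; 15 (S,E)-5-(chloromethyl)-4,4,6-trimethylhepta-2,6-dienal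
Product: 17 spiro dienone aldehyde (C2 methyl enol ether of the spiro-dearomatized acylphloroglucinol with the C10–C7 aldehyde arm; C3 S, C11 S, C13 S; C10 trans to the isopropenyl group and syn to C4), via chromanol lactol 16 (not isolated)
Conditions: (S)-α,α-diphenylprolinol trimethylsilyl ether (20 mol %), PhCO2H (20 mol %), toluene, 0 °C to rt; then DMF, NaI (0.2 equiv), K2CO3 (2.5 equiv), 50 °C; aq. NH4Cl
Reagents that add atoms: none
Why: The (S)-diarylprolinol silyl ether turns enal 15 into an (E)-iminium ion with one face blocked, so C3 of 5 (ortho to the free C4 hydroxyl, para to the chelated C9 hydroxyl) adds to C11 from the open face and sets C11 (S) under catalyst control, the aldehyde then resting as the six-membered lactol 16 on the C4 oxygen, the only hydroxyl next to C3. NaI exchanges the chloride and K2CO3 forms the C9 phenolate, whose para carbon C3 displaces the halide in a 5-exo-tet closure that builds the spiro cyclopentane C3–C11–C12–C13–C14 and dearomatizes the ring to the cross-conjugated dienone. The closest known reactions are the iminium-catalysed Friedel–Crafts addition of phenols to enals with chromanol formation and the base-mediated aryl-participated (Ar1-5) spiroalkylation of para-hydroxyaryl alkyl halides. C3 is set by the substrate, because the lactol ties C10 to the C4 oxygen and, should the lactol open, the C2 methoxy group is the larger flank (the C4 hydroxyl is deliberately left unprotected), so the C11 hydrogen turns to C2 and C10 to C4. C-alkylation is secured because closure through the C4 oxygen would need a seven-membered ring and the C2 oxygen is capped, and the site is unambiguous because C3 is the only free ring carbon. The step needs the iminium addition to tolerate the quaternary neighbour of the β-carbon, which is the main risk of the route.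

Step 10
Reactants: 17 spiro dienone aldehyde; 18 isopropenylmagnesium bromide
Product: 19 C7 allylic alcohol (C7 epimers)
Conditions: 18 (3 equiv), THF, −78 to −30 °C; aq. NH4Cl
Reagents that add atoms: none
Why: Grignard 1,2-addition to the aldehyde, the only unhindered carbonyl once the first equivalent has turned the vinylogous acid (C4–OH/C5/C9) into its magnesium enolate and opened the lactol; the C7 carbinol forms as an epimer mixture that is erased in step 11.

Step 11
Reactants: 19 C7 allylic alcohol
Product: 20 C7 isopropenyl ketone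
Conditions: MnO2 (excess), CH2Cl2, rt
Reagents that add atoms: none
Why: MnO2 oxidation is specific for the allylic alcohol and should leave the enolized dione, the enol ether and the isolated alkenes alone.

Step 12
Reactants: 20 C7 isopropenyl ketone
Product: 21 2,3-disubstituted buta-1,3-diene (C6H2=C7–C8(CH3)=CH2)
Conditions: Ph3PCH3Br (3.5 equiv), KOt-Bu (3.3 equiv), THF, 0 °C to rt
Reagents that add atoms: methyltriphenylphosphonium bromide, C[P+](c1ccccc1)(c1ccccc1)c1ccccc1.[Br-]
Why: Wittig methylenation of the C7 ketone, the only ketone neither masked as an enolate nor buried between fully substituted carbons, gives the diene that holds C6, C7 and C8.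

Step 13
Reactants: 21 2,3-disubstituted buta-1,3-diene
Product: 22 bicyclo[4.3.1] dione with the C5–C6 bond and the C7=C8 isopropylidene group
Conditions: Pd(PPh3)4 (5 mol %), THF, 60 °C
Reagents that add atoms: none
Why: Pd-catalysed hydroalkylation of a 1,3-diene by a 1,3-dicarbonyl compound, in which the acidic C5–H protonates zerovalent palladium, hydropalladation gives the 1,1-dimethylallyl complex C6–C7–C8, and the C5 enolate attacks its unhindered CH2 end C6 in a seven-membered ring closure, C5 being set because C6 can only reach the ring face that carries C11.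

Step 14
Reactants: 22 bicyclo[4.3.1] dione
Product: 23 7-iodo cage trione
Conditions: bis(pyridine)iodonium tetrafluoroborate (1.1 equiv), CH2Cl2, −60 to 0 °C; aq. Na2S2O3
Reagents that add atoms: bis(pyridine)iodonium tetrafluoroborate, c1cc[n+](cc1)[I-][n+]1ccccc1.F[B-](F)(F)F
Why: Iodonium-induced carbocyclization, in which the tetrasubstituted C7=C8 bond is by far the most nucleophilic alkene, its iodonium ion forms on the outer face, and the enol ether carbon C1 opens it at C8 from inside in an anti six-membered closure that completes the cage and sets C1 and C7, after which pyridine demethylates the C2 oxocarbenium ion, so that no protic acid or free hydroxyl is present.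

Step 15
Reactants: 23 7-iodo cage trione
Product: 24 CNP0280463.1
Conditions: Bu3SnH (1.5 equiv), AIBN (cat.), benzene, 80 °C
Reagents that add atoms: none
Why: Radical dehalogenation, in which the bridgehead C7 radical can take hydrogen only from the outer face, so the cage fixes the configuration, while ketones and isolated alkenes do not react.

Compound list
1 | 5-methoxyresorcinol (5-methoxybenzene-1,3-diol) | COc1cc(O)cc(O)c1 | starting material
2 | isobutyric acid | CC(C)C(=O)O | starting material
3 | 1-(2,4-dihydroxy-6-methoxyphenyl)-2-methylpropan-1-one | CC(C)C(=O)c1c(OC)cc(O)cc1O | intermediate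
4 | geranyl bromide | CC(C)=CCC/C(C)=C/CBr | starting material
5 | 1-[3-[(2E)-3,7-dimethylocta-2,6-dien-1-yl]-2,4-dihydroxy-6-methoxyphenyl]-2-methylpropan-1-one (2-isobutyryl-4-geranylphloroglucinol, methyl ether at the C2 oxygen) | CC(C)C(=O)c1c(OC)cc(O)c(C/C=C(\C)CCC=C(C)C)c1O | intermediate
6 | furan-2(5H)-one | O=C1OCC=C1 | starting material
7 | 4,4,5,5-tetramethyl-2-(prop-1-en-2-yl)-1,3,2-dioxaborolane | C=C(C)B1OC(C)(C)C(C)(C)O1 | starting material
8 | (R)-4-(prop-1-en-2-yl)dihydrofuran-2(3H)-one | O=C1C[C@@H](CO1)C(C)=C | intermediate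
9 | (4R)-3-methyl-4-(prop-1-en-2-yl)dihydrofuran-2(3H)-one (C3 epimers, not isolated) | O=C1C(C)[C@@H](CO1)C(C)=C | intermediate
10 | (S)-3,3-dimethyl-4-(prop-1-en-2-yl)dihydrofuran-2(3H)-one | O=C1C(C)(C)[C@@H](CO1)C(C)=C | intermediate
11 | (4S)-3,3-dimethyl-4-(prop-1-en-2-yl)tetrahydrofuran-2-ol (anomers) | OC1OC[C@@H](C(C)=C)C1(C)C | intermediate
12 | (S)-3,3-dimethyl-2-(prop-1-en-2-yl)pent-4-en-1-ol | C=CC(C)(C)[C@@H](CO)C(C)=C | intermediate
13 | (S)-4-(chloromethyl)-3,3,5-trimethylhexa-1,5-diene | C=CC(C)(C)[C@@H](CCl)C(C)=C | intermediate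
14 | (E)-but-2-enal (crotonaldehyde) | C/C=C/C=O | starting material
15 | (S,E)-5-(chloromethyl)-4,4,6-trimethylhepta-2,6-dienal | O=C/C=C/C(C)(C)[C@@H](CCl)C(C)=C | intermediate
16 | chromanol lactol: C3 of 5 bonded to C11 (S), aldehyde closed as hemiacetal on the C4 oxygen (anomers, not isolated) | CC(C)C(=O)c1c(OC)c2[C@H](C(C)(C)[C@@H](CCl)C(C)=C)CC(O)Oc2c(C/C=C(\C)CCC=C(C)C)c1O | intermediate
17 | spiro dienone aldehyde: C2 methyl enol ether of the spiro-dearomatized acylphloroglucinol with the C10–C7 aldehyde arm (C3 S, C11 S, C13 S; in equilibrium with its lactol on the C4 oxygen) | O=CC[C@H]1C(C)(C)[C@H](C(C)=C)C[C@]12C(OC)=C(C(=O)C(C)C)C(=O)C(C/C=C(\C)CCC=C(C)C)=C2O | intermediate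
18 | isopropenylmagnesium bromide | C=C(C)[Mg]Br | starting material
19 | C7 allylic alcohol (C7 epimers) | C=C(C)C(O)C[C@H]1C(C)(C)[C@H](C(C)=C)C[C@]12C(OC)=C(C(=O)C(C)C)C(=O)C(C/C=C(\C)CCC=C(C)C)=C2O | intermediate
20 | C7 isopropenyl ketone | C=C(C)C(=O)C[C@H]1C(C)(C)[C@H](C(C)=C)C[C@]12C(OC)=C(C(=O)C(C)C)C(=O)C(C/C=C(\C)CCC=C(C)C)=C2O | intermediate
21 | 2,3-disubstituted buta-1,3-diene | C=C(C)C(=C)C[C@H]1C(C)(C)[C@H](C(C)=C)C[C@]12C(OC)=C(C(=O)C(C)C)C(=O)C(C/C=C(\C)CCC=C(C)C)=C2O | intermediate
22 | bicyclo[4.3.1] dione with C5–C6 bond, C7=C8 isopropylidene and C2 methyl enol ether | CC(C)=C1C[C@H]2C(C)(C)[C@H](C(C)=C)C[C@]23C(OC)=C(C(=O)C(C)C)C(=O)[C@](C/C=C(\C)CCC=C(C)C)(C1)C3=O | intermediate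
23 | 7-iodo cage trione (target with iodine in place of the C7 hydrogen) | C=C(C)[C@@H]1C[C@@]23C(=O)[C@@]4(C/C=C(\C)CCC=C(C)C)C[C@@](I)(C[C@H]2C1(C)C)C(C)(C)[C@](C(=O)C(C)C)(C4=O)C3=O | intermediate
24 | CNP0280463.1 | C=C(C)[C@@H]1C[C@@]23C(=O)[C@@]4(C/C=C(\C)CCC=C(C)C)C[C@@H](C[C@H]2C1(C)C)C(C)(C)[C@](C(=O)C(C)C)(C4=O)C3=O | target

Total step count: 15. Longest linear sequence: 13 steps (6 to 24, steps 3–15).

Steps most likely to fail

Step 9. The iminium conjugate addition may be too slow at a β-carbon that bears a quaternary neighbour, so that reversible 1,2-addition and condensation divert the material. Catalyst control at C11 may also be eroded by the resident C13 centre, and the face of ring closure may leak. The fallback sets out from 15 and 5 and returns at 17. Enal 15 is converted with HC(OMe)3 and pyridinium p-toluenesulfonate in MeOH into (S,E)-5-(chloromethyl)-1,1-dimethoxy-4,4,6-trimethylhepta-2,6-diene F1. Catalytic TMSOTf (CH2Cl2, −78 °C) ionizes it to the 1-methoxyallyl cation, a far stronger electrophile than the iminium ion, which alkylates C3 of 5 at C11. The enol ether so formed closes onto the C4 hydroxyl to the 2-methoxychroman F2. C11 is not controlled here, so the two C11 epimers (diastereomers, because C13 is fixed) are separated by chromatography. K2CO3 and NaI in DMF then close the spiro ring on the acetal-tethered substrate to the spiro cyclic acetal F3, and pyridinium p-toluenesulfonate in wet acetone unmasks 17.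

Step 14. The iodonium ion may be intercepted at the geranyl or isopropenyl alkenes or by a carbonyl oxygen, or the bond between two fully substituted carbons may not form. The fallback sets out from 22 and returns at 24. Dimethyldioxirane (1 equiv, acetone, −78 °C) epoxidizes the tetrasubstituted C7=C8 bond from its outer face to the epoxide F4. TMSOTf and 2,6-lutidine (CH2Cl2, −78 °C) let the enol ether carbon C1 open the epoxide at C8 (epoxide-opening cation–enol ether cyclization); lutidine demethylates the oxocarbenium ion, and acidic work-up gives the 7-hydroxy cage trione F5. SOCl2 and pyridine convert the bridgehead alcohol with retention into the 7-chloro cage trione F6, which Bu3SnH and AIBN reduce to 24.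

Step 13. Hydropalladation may start at the wrong diene terminus, the enol oxygen may be allylated, or the seven-membered ring closure may be too slow. The fallback sets out from 21 and returns at 22. N-Bromosuccinimide (1 equiv, CH2Cl2, 0 °C) brominates the enolic C5 to the C5 bromide F7. Slow addition of Bu3SnH with AIBN (benzene, 80 °C) generates the C5 radical, which adds to the diene terminus C6 (7-endo), and the allyl radical takes hydrogen at its CH2 end to give 22.

Further compounds
F1 | step 9 | (S,E)-5-(chloromethyl)-1,1-dimethoxy-4,4,6-trimethylhepta-2,6-diene | COC(OC)/C=C/C(C)(C)[C@@H](CCl)C(C)=C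
F2 | step 9 | 2-methoxychroman (cyclic methyl acetal of lactol 16 on the C4 oxygen, C11 S) | CC(C)C(=O)c1c(OC)c2[C@H](C(C)(C)[C@@H](CCl)C(C)=C)CC(OC)Oc2c(C/C=C(\C)CCC=C(C)C)c1O
F3 | step 9 | spiro cyclic acetal (17 with C7 closed as methyl acetal on the C4 oxygen) | COC1C[C@H]2C(C)(C)[C@H](C(C)=C)C[C@]23C(OC)=C(C(=O)C(C)C)C(=O)C(C/C=C(\C)CCC=C(C)C)=C3O1
F4 | step 14 | C7–C8 epoxide of 22 | CC1(C)OC12C[C@H]3C(C)(C)[C@H](C(C)=C)C[C@]34C(OC)=C(C(=O)C(C)C)C(=O)[C@](C/C=C(\C)CCC=C(C)C)(C2)C4=O
F5 | step 14 | 7-hydroxy cage trione | C=C(C)[C@@H]1C[C@@]23C(=O)[C@@]4(C/C=C(\C)CCC=C(C)C)C[C@@](O)(C[C@H]2C1(C)C)C(C)(C)[C@](C(=O)C(C)C)(C4=O)C3=O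
F6 | step 14 | 7-chloro cage trione | C=C(C)[C@@H]1C[C@@]23C(=O)[C@@]4(C/C=C(\C)CCC=C(C)C)C[C@@](Cl)(C[C@H]2C1(C)C)C(C)(C)[C@](C(=O)C(C)C)(C4=O)C3=O
F7 | step 13 | C5 bromide of 21 | C=C(C)C(=C)C[C@H]1C(C)(C)[C@H](C(C)=C)C[C@]12C(OC)=C(C(=O)C(C)C)C(=O)C(Br)(C/C=C(\C)CCC=C(C)C)C2=O
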